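**Strategy.** The route rests on disconnecting C3–C4 of ring C. Both carbons carry oxygen in the flavonol, and both are available as formyl carbons held in a 1,6-relationship by O1 and C2. A carbene-catalysed crossed benzoin reaction can therefore join them with polarity reversal at the ring A formyl carbon, closing ring C as a 3-hydroxyflavanone in one operation. The precursor is an aryl ether dialdehyde: a ring A salicylaldehyde (8-OMe, O5 and O7 as SEM ethers) whose phenol oxygen carries a 1-(4-prenyloxyphenyl)-2-oxoethyl group. Dehydrogenation, O3-prenylation and fluoride deprotection finish the flavone; all stereochemistry is transient.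

Key step: step 9

Remark: the target is achiral and every intermediate with a stereocentre at C2 is racemic; where a SMILES string shows configuration, one enantiomer is drawn to mark relative configuration only. SEM = 2-(trimethylsilyl)ethoxymethyl, SEM-oxy = [2-(trimethylsilyl)ethoxy]methoxy, prenyl = 3-methylbut-2-enyl.

**Route**

Step 1
Reactants: 1 2,4,6-trihydroxybenzaldehyde
Product: 2 2-hydroxy-4,6-bis(SEM-oxy)benzaldehyde
Conditions: SEMCl (2.1 equiv), i-Pr2NEt (2.5 equiv), CH2Cl2/THF, 0 °C to rt
Reagents that add atoms: 2-(trimethylsilyl)ethoxymethyl chloride, C[Si](C)(C)CCOCCl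
Why: Williamson-type O-alkylation with an α-chloro ether, in which the 4-OH and one ortho OH are etherified while the remaining ortho hydroxyl is held in a hydrogen bond to the formyl oxygen and stays free when only two equivalents are used.

Step 2
Reactants: 2 2-hydroxy-4,6-bis(SEM-oxy)benzaldehyde
Product: 4 3,5-bis(SEM-oxy)benzene-1,2-diol, via aryl formate 3 (not isolated)
Conditions: 30% aq. H2O2 (1.2 equiv), NaOH (2 equiv), THF/H2O, 0 °C, argon
Reagents that add atoms: hydrogen peroxide, OO
Why: Dakin oxidation, in which hydroperoxide adds to the formyl group of the ortho-hydroxybenzaldehyde, the electron-rich aryl group migrates to oxygen and formate 3 is saponified in the flask; degassed solvents at low temperature protect the oxidation-prone catechol, and the SEM acetals are inert to base.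

Step 3
Reactants: 4 3,5-bis(SEM-oxy)benzene-1,2-diol
Product: 6 2,3-dihydroxy-4,6-bis(SEM-oxy)benzaldehyde, via hydroxymethyl catechol 5 (not isolated)
Conditions: MgCl2 (3 equiv), Et3N (4 equiv), (CH2O)n (6 equiv), THF, reflux, argon
Reagents that add atoms: paraformaldehyde (as formaldehyde), C=O
Why: Casnati–Skattebøl ortho-formylation, in which the magnesium phenoxide at O1 delivers formaldehyde to C6, the only free ortho position, and the hydroxymethyl compound 5 is dehydrogenated by a second formaldehyde through an Oppenauer-type hydride transfer; C4 between the two SEM ethers has no neighbouring phenoxide and should not react.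

Step 4
Reactants: 6 2,3-dihydroxy-4,6-bis(SEM-oxy)benzaldehyde
Product: 7 2-hydroxy-3-methoxy-4,6-bis(SEM-oxy)benzaldehyde
Conditions: NaH (2.1 equiv), DMSO, rt; then MeI (1.0 equiv), rt
Reagents that add atoms: iodomethane, CI
Why: Regioselective Williamson methylation of the dianion, in which the O2 phenoxide is chelated and conjugated to the formyl group, so the more basic O3 phenoxide takes the single equivalent of MeI, as in the known 3-O-alkylation of 2,3-dihydroxybenzaldehyde.

Step 5
Reactants: 8 methyl 4-hydroxymandelate (racemic); 9 prenyl bromide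
Product: 10 methyl 2-hydroxy-2-(4-prenyloxyphenyl)acetate (racemic)
Conditions: K2CO3, acetone, 50 °C
Reagents that add atoms: none
Why: Williamson ether synthesis, in which K2CO3 deprotonates only the phenol, so SN2 reaction with the primary allylic bromide leaves the secondary alcohol and the ester untouched.

Step 6
Reactants: 7 2-hydroxy-3-methoxy-4,6-bis(SEM-oxy)benzaldehyde; 10 methyl 2-hydroxy-2-(4-prenyloxyphenyl)acetate
Product: 11 methyl 2-[2-formyl-6-methoxy-3,5-bis(SEM-oxy)phenoxy]-2-(4-prenyloxyphenyl)acetate (racemic)
Conditions: PPh3, diisopropyl azodicarboxylate (DIAD), THF, 0 °C to rt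
Reagents that add atoms: none
Why: Mitsunobu reaction, in which the acidic salicylaldehyde phenol protonates the betaine and displaces the activated benzylic alcohol with inversion (of no consequence in the racemic series), forming the aryl ether without base and so without aldol closure onto the ortho formyl group.

Step 7
Reactants: 11 methyl 2-[2-formyl-6-methoxy-3,5-bis(SEM-oxy)phenoxy]-2-(4-prenyloxyphenyl)acetate
Product: 12 2-[2-(hydroxymethyl)-6-methoxy-3,5-bis(SEM-oxy)phenoxy]-2-(4-prenyloxyphenyl)ethanol (racemic)
Conditions: LiAlH4, THF, 0 °C; basic (Fieser) work-up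
Reagents that add atoms: none
Why: Hydride reduction of the aldehyde and the ester with LiAlH4, to which aryl, SEM and prenyl ethers are inert; the basic work-up is chosen because the trioxygenated benzylic alcohol ionises readily in acid.

Step 8
Reactants: 12 2-[2-(hydroxymethyl)-6-methoxy-3,5-bis(SEM-oxy)phenoxy]-2-(4-prenyloxyphenyl)ethanol
Product: 13 3-methoxy-2-[2-oxo-1-(4-prenyloxyphenyl)ethoxy]-4,6-bis(SEM-oxy)benzaldehyde (racemic)
Conditions: Dess–Martin periodinane (2.4 equiv), pyridine, CH2Cl2, 0 °C to rt; used crude at once
Reagents that add atoms: none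
Why: Dess–Martin oxidation of both alcohols under pyridine buffer, a neutral and non-enolising method that neither ionises the electron-rich benzylic position nor exposes the enolisable α-aryloxy aldehyde to strong base; lactone formation is not expected because the only lactol available is a seven-membered one of a deactivated aryl aldehyde.

Step 9
Reactants: 13 3-methoxy-2-[2-oxo-1-(4-prenyloxyphenyl)ethoxy]-4,6-bis(SEM-oxy)benzaldehyde
Product: 14 trans-3-hydroxy-8-methoxy-4'-prenyloxy-5,7-bis(SEM-oxy)flavanone (racemic)
Conditions: 2-(pentafluorophenyl)-6,7-dihydro-5H-pyrrolo[2,1-c][1,2,4]triazol-2-ium tetrafluoroborate (15 mol%), Et3N (20 mol%), toluene (0.02 M), rt, argon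
Reagents that add atoms: none
Why: The triazolylidene released by Et3N adds to the ring A formyl carbon, proton transfer gives the Breslow enaminol, and this acyl anion equivalent attacks the aliphatic aldehyde; collapse of the adduct returns the carbene and leaves the C4 ketone and the C3 carbinol. This is an intramolecular crossed benzoin reaction of the kind known for 2-(2-oxoalkoxy)benzaldehydes, which give 3-hydroxychroman-4-ones. Ring C closes in a 6-exo-trig mode, the C3–C4 bond being its only new bond. The C3 stereocentre is controlled by the existing C2 centre: attack anti to the C2 aryl group and, because C3 is alpha to the ketone, equilibration under Et3N should lead to the 2,3-trans isomer with aryl and hydroxyl both equatorial. The step needs C–C bond formation to outrun aryloxide loss from an enaminol formed at the aliphatic aldehyde, aldol closure through the C2 enol, and intermolecular benzoin reaction; the 1,6-spacing of the formyl carbons through O1 and C2, the alpha-branching at C2 that slows carbene entry there, and the quaternary C2 of the aldol adduct (which cannot dehydrate and so reverts) secure this, supported by a weakly basic N-C6F5 carbene that favours benzoin over redox pathways. Should the carbene nevertheless enter at the aliphatic aldehyde and close the ring, the isomeric ketol results and is carried to the same flavonol in step 10.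

Step 10
Reactants: 14 trans-3-hydroxy-8-methoxy-4'-prenyloxy-5,7-bis(SEM-oxy)flavanone
Product: 16 3-hydroxy-8-methoxy-4'-prenyloxy-5,7-bis(SEM-oxy)flavone, via flavan-3,4-dione 15 (not isolated)
Conditions: Cu(OAc)2 (20 mol%), air, pyridine/MeOH, rt
Reagents that add atoms: none
Why: Copper-catalysed aerobic dehydrogenation of an α-ketol to a 1,2-diketone, in which Cu(OAc)2 oxidises the enediol of 14 and is reoxidised by air, and dione 15 enolises towards C2 to give the aromatic pyranone, erasing both stereocentres; room temperature keeps the ethers, SEM groups and prenyl alkene untouched and avoids oxidative cleavage of the flavonol.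

Step 11
Reactants: 16 3-hydroxy-8-methoxy-4'-prenyloxy-5,7-bis(SEM-oxy)flavone; 9 prenyl bromide
Product: 17 8-methoxy-3,4'-diprenyloxy-5,7-bis(SEM-oxy)flavone
Conditions: K2CO3, acetone, 50 °C
Reagents that add atoms: none
Why: Williamson ether synthesis, in which the 3-OH is the only free hydroxyl and its enolate-like anion is O-alkylated by the primary allylic bromide.

Step 12
Reactants: 17 8-methoxy-3,4'-diprenyloxy-5,7-bis(SEM-oxy)flavone
Product: 18 5,7-dihydroxy-8-methoxy-3,4'-diprenyloxyflavone
Conditions: Bu4NF (6 equiv), THF/DMPU, 50 °C; aq. NH4Cl work-up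
Reagents that add atoms: none
Why: Fluoride-induced fragmentation of the SEM ethers, in which fluoride attacks silicon, ethene and formaldehyde are expelled and the acidic 5- and 7-phenoxides are released under basic conditions that leave the acid-sensitive prenyl ethers and the methyl ether intact.

**Compound list**

1 | 2,4,6-trihydroxybenzaldehyde | O=Cc1c(O)cc(O)cc1O | starting material
2 | 2-hydroxy-4,6-bis(SEM-oxy)benzaldehyde | O=Cc1c(O)cc(OCOCC[Si](C)(C)C)cc1OCOCC[Si](C)(C)C | intermediate
3 | 2-hydroxy-4,6-bis(SEM-oxy)phenyl formate | O=COc1c(O)cc(OCOCC[Si](C)(C)C)cc1OCOCC[Si](C)(C)C | intermediate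
4 | 3,5-bis(SEM-oxy)benzene-1,2-diol | Oc1c(O)cc(OCOCC[Si](C)(C)C)cc1OCOCC[Si](C)(C)C | intermediate
5 | 3-(hydroxymethyl)-4,6-bis(SEM-oxy)benzene-1,2-diol | OCc1c(O)c(O)c(OCOCC[Si](C)(C)C)cc1OCOCC[Si](C)(C)C | intermediate
6 | 2,3-dihydroxy-4,6-bis(SEM-oxy)benzaldehyde | O=Cc1c(O)c(O)c(OCOCC[Si](C)(C)C)cc1OCOCC[Si](C)(C)C | intermediate
7 | 2-hydroxy-3-methoxy-4,6-bis(SEM-oxy)benzaldehyde | O=Cc1c(O)c(OC)c(OCOCC[Si](C)(C)C)cc1OCOCC[Si](C)(C)C | intermediate
8 | methyl 4-hydroxymandelate (racemic) | COC(=O)C(O)c1ccc(O)cc1 | starting material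
9 | prenyl bromide (1-bromo-3-methylbut-2-ene) | CC(C)=CCBr | starting material
10 | methyl 2-hydroxy-2-(4-prenyloxyphenyl)acetate (racemic) | COC(=O)C(O)c1ccc(OCC=C(C)C)cc1 | intermediate
11 | methyl 2-[2-formyl-6-methoxy-3,5-bis(SEM-oxy)phenoxy]-2-(4-prenyloxyphenyl)acetate (racemic, one enantiomer drawn) | CC(C)=CCOc1ccc(cc1)[C@@H](Oc1c(OC)c(OCOCC[Si](C)(C)C)cc(OCOCC[Si](C)(C)C)c1C=O)C(=O)OC | intermediate
12 | 2-[2-(hydroxymethyl)-6-methoxy-3,5-bis(SEM-oxy)phenoxy]-2-(4-prenyloxyphenyl)ethanol (racemic, one enantiomer drawn) | CC(C)=CCOc1ccc(cc1)[C@@H](Oc1c(OC)c(OCOCC[Si](C)(C)C)cc(OCOCC[Si](C)(C)C)c1CO)CO | intermediate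
13 | 3-methoxy-2-[2-oxo-1-(4-prenyloxyphenyl)ethoxy]-4,6-bis(SEM-oxy)benzaldehyde (racemic, one enantiomer drawn) | CC(C)=CCOc1ccc(cc1)[C@@H](Oc1c(OC)c(OCOCC[Si](C)(C)C)cc(OCOCC[Si](C)(C)C)c1C=O)C=O | intermediate
14 | trans-3-hydroxy-8-methoxy-4'-prenyloxy-5,7-bis(SEM-oxy)flavanone (racemic, (2R,3R) enantiomer drawn) | CC(C)=CCOc1ccc(cc1)[C@@H]1[C@@H](O)C(=O)c2c(OCOCC[Si](C)(C)C)cc(OCOCC[Si](C)(C)C)c(OC)c2O1 | intermediate
15 | 8-methoxy-4'-prenyloxy-5,7-bis(SEM-oxy)flavan-3,4-dione (racemic, one enantiomer drawn) | CC(C)=CCOc1ccc(cc1)[C@@H]1C(=O)C(=O)c2c(OCOCC[Si](C)(C)C)cc(OCOCC[Si](C)(C)C)c(OC)c2O1 | intermediate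
16 | 3-hydroxy-8-methoxy-4'-prenyloxy-5,7-bis(SEM-oxy)flavone | COc1c(OCOCC[Si](C)(C)C)cc(OCOCC[Si](C)(C)C)c2c(=O)c(O)c(-c3ccc(OCC=C(C)C)cc3)oc12 | intermediate
17 | 8-methoxy-3,4'-diprenyloxy-5,7-bis(SEM-oxy)flavone | COc1c(OCOCC[Si](C)(C)C)cc(OCOCC[Si](C)(C)C)c2c(=O)c(OCC=C(C)C)c(-c3ccc(OCC=C(C)C)cc3)oc12 | intermediate
18 | 5,7-dihydroxy-8-methoxy-3,4'-diprenyloxyflavone | COc1c(O)cc(O)c2c(=O)c(OCC=C(C)C)c(-c3ccc(OCC=C(C)C)cc3)oc12 | target

**Step count and risks**

Total step count: 12. Longest linear sequence: 11 steps (steps 1–4 and 6–12, from 1 to 18); step 5 is a one-step branch.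

Steps most likely to fail:

1. Step 9. The carbene may enter at the aliphatic formyl group and the resulting enaminol may expel the ring A aryloxide (internal redox to an aryl ester), or amine-mediated enolisation at C2 may divert material into aldol products, so that ring C does not close. Fallback: from 13, the same two formyl carbons are joined reductively by intramolecular pinacol coupling with SmI2 (THF, t-BuOH, −78 °C). The aryl aldehyde should be reduced first, so the ketyl sits at C4 and cannot expel the aryloxide. This should give 2,3-trans-3,4-cis-8-methoxy-4'-prenyloxy-5,7-bis(SEM-oxy)flavan-3,4-diol F1, with other diastereomers equally usable. Oxidation of both carbinols with 2-iodoxybenzoic acid in DMSO at rt, which does not cleave 1,2-diols, should give dione 15, whose enolisation brings the material back to the route at 16.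

2. Step 6. Substitution at the hindered, hydrogen-bonded phenol flanked by formyl and methoxy groups may be slow, so that the activated benzylic oxyphosphonium ion decomposes or is captured by the hydrazide instead. Fallback: from 10, Appel bromination (PPh3, CBr4, CH2Cl2, 0 °C) should give methyl 2-bromo-2-(4-prenyloxyphenyl)acetate F2. SN2 O-alkylation of phenol 7 with it (K2CO3, DMF, rt, kept mild to avoid aldol closure onto the formyl group) comes back to the route at 11.

3. Step 3. Air oxidation of the very electron-rich catechol, or sluggish turnover of its magnesium chelate, may leave conversion to the aldehyde low. Fallback: from 2, electrophilic bromination ortho to the free phenol (N-bromosuccinimide, CH2Cl2, 0 °C) should give 3-bromo-2-hydroxy-4,6-bis(SEM-oxy)benzaldehyde F3. Ullmann-type methoxylation (NaOMe, CuBr, DMF/MeOH, 110 °C), analogous to the conversion of 5-bromovanillin into syringaldehyde, comes back to the route at 7 and bypasses 4 and 6.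

Further compounds
F1 | step 9 | 2,3-trans-3,4-cis-8-methoxy-4'-prenyloxy-5,7-bis(SEM-oxy)flavan-3,4-diol (racemic, one enantiomer drawn) | CC(C)=CCOc1ccc(cc1)[C@@H]1[C@@H](O)[C@@H](O)c2c(OCOCC[Si](C)(C)C)cc(OCOCC[Si](C)(C)C)c(OC)c2O1
F2 | step 6 | methyl 2-bromo-2-(4-prenyloxyphenyl)acetate (racemic) | COC(=O)C(Br)c1ccc(OCC=C(C)C)cc1
F3 | step 3 | 3-bromo-2-hydroxy-4,6-bis(SEM-oxy)benzaldehyde | O=Cc1c(O)c(Br)c(OCOCC[Si](C)(C)C)cc1OCOCC[Si](C)(C)C
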